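(The runs are calculated for substances that don't exist, noise included.)

Early in this flask substrate drops fast and both mono adducts rise together, and what interests me is what happens after that. The flask is the autumn run carried on to a later time.

| flask | substrate | coupling partner | remark | time |
|---|---|---|---|---|
| autumn | 0.062 M | 0.112 M | the very flask that is asked about, followed so far |  |
| flask | 0.062 M | 0.112 M |  | 10 min |

- autumn (time / s: substrate / %, first product / %, other mono adduct / %): 10.0: 40.3, 26.6, 29.1; 15.0: 28.2, 31.9, 33.3; 25.0: 15.6, 37.3, 36.8; 40.0: 8.2, 39.7, 37.1; 80.0: 3.1, 39.6, 31.0; 120: 2.1, 37.2, 25.9

(each reading ± 0.3 percentage points)

- a reading or a percentage of first product counts all its forms, free or not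

- the substrate standing at 10 min, as a percentage of the substrate charged
- the first product standing at 10 min, as a percentage of the substrate charged
- the other mono adduct standing at 10 min, as a percentage of the substrate charged
- the bis adduct standing at 10 min, as a percentage of the substrate charged

1. The readings leave a gap, which I count as bis adduct: 26.3% at 80.0 s and 34.8% at 120 s.

2. End state: a mono adduct holds one coupling partner and a bis adduct two. So I carry the partner surplus, the coupling partner charged minus the substrate charged, over the substrate charged: 80.6%. If coupling partner goes nowhere but into adducts, partner left equals surplus plus standing substrate minus bis adduct. The surplus is below the whole charge, so coupling partner is the limiting reagent of the second addition.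

3. Speed: as a working assumption I neglect substrate and lump the second addition into one law, monos times partner left. The logarithm of their ratio, measured against its starting value, then grows in proportion to time. The reading at 120 s gives a slope of 0.00114 s⁻¹.

4. Carrying that slope to 10 min gives bis adduct at 67.4%, and I commit to that. I do not split the monos.

5. The weak link is a slope from one differenced reading. The reading at 80.0 s gives 0.00112 s⁻¹ and bis adduct at 67.0%.

The forecast says substrate 1.3%, first product 26%, other mono adduct 6.5%, bis adduct 66%, on the ground that “It then stalls well above the second-order prediction, so something feeds it back.”

The flask gives substrate 5.06%, first product 14.0%, other mono adduct 14.2%, bis adduct 66.8%.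

    substrate + coupling partner ⇌ first product (K = 26.0 M⁻¹, k = 0.500 M⁻¹ s⁻¹)
    substrate + coupling partner → other mono adduct (k = 0.550 M⁻¹ s⁻¹)
    crystals ⇌ first product, rate k3*(cs3 - [first product]) while solid is left; crystals form when [first product] > cs3 (solubility = 1.90 mM, k = 4.80 s⁻¹)
    coupling partner → decomposition product (k = 1.70 × 10⁻⁴ s⁻¹)
    coupling partner + other mono adduct → bis adduct (k = 0.180 M⁻¹ s⁻¹)
    coupling partner + first product → bis adduct (k = 0.310 M⁻¹ s⁻¹)

In this flask the forward half-lives of substrate at charged concentrations, 0.21 min to first product and 0.19 min to other mono adduct, are short against the 10 min asked . By that time bis adduct stands at 66.8% under the surplus of 80.6%, and the forecast's first product is 12 percentage points high. At 10 min, 10.9% of this flask's 14.0% first product is crystals, and the scheme has no step from crystals to bis adduct, so my single slope stands in for two steps, on other mono adduct and on dissolved first product. Left until 100 min, this flask holds bis adduct at 79.9%. The neighbour flask with 0.037 M of substrate has a surplus of 203%, above its whole charge, and at 10 min it holds bis adduct at 97.9%.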